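**Plan**

- Retrosynthesis: the two phenols are masked as benzyl ethers and the methyls C9 and C9′ are traced back through CH2OMs and CH2OH to CH2Bpin. The cuts then fall at C8–C9 and C8′–C9′ (boron-to-carbon 1,2-shifts), at the two C–B bonds on C8 and C8′ (syn-diboration), and last at C8=C8′ (homometathesis of a protected 4-allyl-2,6-dimethoxyphenol).
- Forward: no ring is made. Two C6–C3 units are joined at C8–C8′ by Z-selective homocoupling, C9 and C9′ are added in one flask, boron is exchanged for oxygen and then hydrogen, and the benzyl groups are removed last.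
- Enabling feature: the chain ArC7H2–C8H(C9H3)–C8′H(C9′H3)–C7′H2Ar is acyclic, the only rings being the two syringyl arenes. C8 and C8′ are neighbours with identical substituents and (8R,8′S) configuration, so C9 and C9′ sit as if both had been added to one face of a (Z)-C8=C8′ double bond.
- Stereochemistry: the Z geometry comes from the metathesis catalyst. Syn addition of B–B and retention in both 1,2-shifts convert it into the meso pair, and no later step touches C8 or C8′.

Key step: step 3

Remark: the target SMILES encodes C8 = R and C8′ = S on a constitutionally symmetric chain, which is the meso (achiral) diastereomer. "Single enantiomer" is therefore read as "single meso diastereomer", and only relative configuration has to be controlled.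

**Step 1**
Reactants: 1 4-allyl-2,6-dimethoxyphenol; 2 benzyl bromide
Product: 3 5-allyl-2-(benzyloxy)-1,3-dimethoxybenzene
Conditions: BnBr, K2CO3, DMF, 50 °C
Reagents that add atoms: benzyl bromide, BrCc1ccccc1
Why: Williamson ether synthesis, in which the phenoxide of the 2,6-dimethoxyphenol is O-alkylated by the reactive benzylic bromide while the allyl group is inert to carbonate, and the free phenol must be masked because it would protonate the cyclometalated catalyst of step 2 and consume organolithium in step 3.

**Step 2**
Reactants: 3 5-allyl-2-(benzyloxy)-1,3-dimethoxybenzene (two molecules)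
Product: 4 (Z)-1,4-bis[4-(benzyloxy)-3,5-dimethoxyphenyl]but-2-ene
Conditions: cyclometalated Ru nitrato NHC catalyst (C–H-activated N-adamantyl, N-2,6-diisopropylphenyl; 1 mol%), THF, 35 °C, static vacuum; stopped at partial conversion, 3 recycled
Reagents that add atoms: none
Why: Z-selective olefin homometathesis, for which allylarenes are standard substrates of chelated ruthenium catalysts because the side-bound metallacyclobutane places both substituents away from the N-aryl group, with ethylene removal driving the coupling and early termination limiting secondary metathesis and double-bond migration.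

**Step 3**
Reactants: 4 (Z)-1,4-bis[4-(benzyloxy)-3,5-dimethoxyphenyl]but-2-ene; 5 bis(pinacolato)diboron; 6 bromochloromethane
Product: 8 meso-(2R,3S)-2,3-bis[4-(benzyloxy)-3,5-dimethoxybenzyl]-1,4-bis(4,4,5,5-tetramethyl-1,3,2-dioxaborolan-2-yl)butane, via meso-vicinal bis(pinacolboronate) 7 (not isolated)
Conditions: B2pin2 (1.1 equiv), Cs2CO3 (15 mol%), MeOH (5 equiv), THF, 70 °C; volatiles stripped, toluene chase; then BrCH2Cl (6 equiv), n-BuLi (5 equiv), THF, −78 °C → rt, same flask
Reagents that add atoms: bis(pinacolato)diboron, CC1(C)OB(OC1(C)C)B1OC(C)(C)C(C)(C)O1; bromochloromethane (source of chloromethyllithium), ClCBr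
Why: Methoxide adds to one boron of B2pin2 and the resulting sp2–sp3 diboron adduct delivers its sp2 boryl group as a nucleophile to C8 while the charge building up at C8′ is captured on the same face by the second boron, so both C–B bonds form syn and the Z-alkene should give only the meso bis(boronate) 7; this alkoxide-catalysed, transition-metal-free diboration of non-activated internal alkenes is the closest known reaction type and is preferred to Pt(0)/B2pin2 catalysis, which is efficient only for terminal or strained alkenes. Once methanol has been stripped off, chloromethyllithium made in situ from BrCH2Cl and n-BuLi at −78 °C forms a boronate complex at each boron, and on warming each secondary carbon (C8, C8′) shifts from boron to the CH2Cl carbon with retention as chloride leaves, a double Matteson homologation that creates C8–C9 and C8′–C9′. No ring is formed. Both new stereocentres are fixed by the Z geometry of 4 combined with the syn addition, and the stereoretentive 1,2-shifts pass this relationship on unchanged, so a meso product needs no external chiral control. The selectivity required is complete single insertion at both hindered secondary boronates without a second insertion: an excess of carbenoid is generated at −78 °C, where the ate complexes persist and unreacted carbenoid decomposes before migration sets in, and the aryl and benzyl ethers are inert to both stages.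

**Step 4**
Reactants: 8 meso-(2R,3S)-2,3-bis[4-(benzyloxy)-3,5-dimethoxybenzyl]-1,4-bis(4,4,5,5-tetramethyl-1,3,2-dioxaborolan-2-yl)butane
Product: 9 meso-(2R,3S)-2,3-bis[4-(benzyloxy)-3,5-dimethoxybenzyl]butane-1,4-diol
Conditions: 30% H2O2, 3 M NaOH, THF, 0 °C → rt
Reagents that add atoms: hydrogen peroxide, OO
Why: Oxidation of alkylboronic esters by hydroperoxide (carbon shifts from boron to oxygen), which here occurs at the two CH2 groups only, so C8 and C8′ are not involved and the benzyl-protected arenes tolerate the basic peroxide.

**Step 5**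
Reactants: 9 meso-(2R,3S)-2,3-bis[4-(benzyloxy)-3,5-dimethoxybenzyl]butane-1,4-diol
Product: 10 meso-(2R,3S)-2,3-bis[4-(benzyloxy)-3,5-dimethoxybenzyl]butane-1,4-diyl dimethanesulfonate
Conditions: MsCl (3 equiv), Et3N (4 equiv), CH2Cl2, −20 → 0 °C
Reagents that add atoms: methanesulfonyl chloride, CS(Cl)(=O)=O
Why: Sulfonylation of primary alcohols through the sulfene pathway, which is fast enough at low temperature with excess reagent for the second hydroxyl to be mesylated before it can displace the first mesylate.

**Step 6**
Reactants: 10 meso-(2R,3S)-2,3-bis[4-(benzyloxy)-3,5-dimethoxybenzyl]butane-1,4-diyl dimethanesulfonate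
Product: 11 meso-(2R,3S)-1,4-bis[4-(benzyloxy)-3,5-dimethoxyphenyl]-2,3-dimethylbutane
Conditions: LiEt3BH (5 equiv), THF, 0 °C → rt
Reagents that add atoms: none
Why: SN2 hydride displacement of primary sulfonates by lithium triethylborohydride, the standard deoxygenation of β-branched primary mesylates, which occurs at C9 and C9′ only and leaves aryl ethers and both stereocentres untouched.

**Step 7**
Reactants: 11 meso-(2R,3S)-1,4-bis[4-(benzyloxy)-3,5-dimethoxyphenyl]-2,3-dimethylbutane
Product: 12 4,4′-[(2R,3S)-2,3-dimethylbutane-1,4-diyl]bis(2,6-dimethoxyphenol) (CNP0314108.1)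
Conditions: H2 (1 atm), 10% Pd/C, EtOAc–MeOH, rt
Reagents that add atoms: none
Why: Catalytic hydrogenolysis of benzyl aryl ethers over palladium, with no other reducible group present and the saturated chain and its meso stereocentres unaffected.

**Compound list**

1 | 4-allyl-2,6-dimethoxyphenol | COc1cc(CC=C)cc(OC)c1O | starting material
2 | benzyl bromide | BrCc1ccccc1 | starting material
3 | 5-allyl-2-(benzyloxy)-1,3-dimethoxybenzene | COc1cc(CC=C)cc(OC)c1OCc1ccccc1 | intermediate
4 | (Z)-1,4-bis[4-(benzyloxy)-3,5-dimethoxyphenyl]but-2-ene | COc1cc(C/C=C\Cc2cc(OC)c(OCc3ccccc3)c(OC)c2)cc(OC)c1OCc1ccccc1 | intermediate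
5 | bis(pinacolato)diboron | CC1(C)OB(OC1(C)C)B1OC(C)(C)C(C)(C)O1 | starting material
6 | bromochloromethane | ClCBr | starting material
7 | meso-(2R,3S)-1,4-bis[4-(benzyloxy)-3,5-dimethoxyphenyl]-2,3-bis(4,4,5,5-tetramethyl-1,3,2-dioxaborolan-2-yl)butane | COc1cc(C[C@@H](B2OC(C)(C)C(C)(C)O2)[C@@H](B2OC(C)(C)C(C)(C)O2)Cc2cc(OC)c(OCc3ccccc3)c(OC)c2)cc(OC)c1OCc1ccccc1 | intermediate (not isolated)
8 | meso-(2R,3S)-2,3-bis[4-(benzyloxy)-3,5-dimethoxybenzyl]-1,4-bis(4,4,5,5-tetramethyl-1,3,2-dioxaborolan-2-yl)butane | COc1cc(C[C@@H](CB2OC(C)(C)C(C)(C)O2)[C@@H](CB2OC(C)(C)C(C)(C)O2)Cc2cc(OC)c(OCc3ccccc3)c(OC)c2)cc(OC)c1OCc1ccccc1 | intermediate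
9 | meso-(2R,3S)-2,3-bis[4-(benzyloxy)-3,5-dimethoxybenzyl]butane-1,4-diol | COc1cc(C[C@@H](CO)[C@@H](CO)Cc2cc(OC)c(OCc3ccccc3)c(OC)c2)cc(OC)c1OCc1ccccc1 | intermediate
10 | meso-(2R,3S)-2,3-bis[4-(benzyloxy)-3,5-dimethoxybenzyl]butane-1,4-diyl dimethanesulfonate | COc1cc(C[C@@H](COS(C)(=O)=O)[C@@H](COS(C)(=O)=O)Cc2cc(OC)c(OCc3ccccc3)c(OC)c2)cc(OC)c1OCc1ccccc1 | intermediate
11 | meso-(2R,3S)-1,4-bis[4-(benzyloxy)-3,5-dimethoxyphenyl]-2,3-dimethylbutane | COc1cc(C[C@@H](C)[C@@H](C)Cc2cc(OC)c(OCc3ccccc3)c(OC)c2)cc(OC)c1OCc1ccccc1 | intermediate
12 | 4,4′-[(2R,3S)-2,3-dimethylbutane-1,4-diyl]bis(2,6-dimethoxyphenol) | COc1cc(C[C@@H](C)[C@@H](C)Cc2cc(OC)c(O)c(OC)c2)cc(OC)c1O | target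

**Step count and risks**

Total step count: 7. Longest linear sequence: 7 steps (1 → 3 → 4 → 8 → 9 → 10 → 11 → 12).

Steps most likely to fail:

1. Step 3. Boryl transfer to the hindered 1,2-dialkyl alkene may stall, the transient β-boryl carbanion may be protonated by methanol before the second boron arrives (giving a formal hydroboration product), and the second homologation may remain incomplete. The fallback sets out from 4 and changes both the way the B–B bond is activated and the operation. Rhodium(I)-catalysed diboration with bis(catecholato)diboron [(nbd)Rh(acac), Quinap-type P,N ligand, THF, rt] proceeds by oxidative addition, syn insertion and reductive elimination and is established for internal alkenes. It should give the meso vicinal bis(catecholboronate) F1 whichever ligand enantiomer is used, since the product is meso. Pinacol exchange in the same pot then gives 7, which is isolated and purified. A separate double homologation with BrCH2Cl/n-BuLi at −78 °C returns to the route at 8.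

2. Step 2. Z geometry may be eroded by secondary metathesis of the product, and ruthenium hydride species may move the double bond into conjugation with the arene. Any E-alkene carried forward would end as the racemic diastereomer after step 3. The fallback sets out from 3 and builds the alkene by carbonyl olefination. Lemieux–Johnson cleavage of 3 (cat. OsO4, NaIO4, 2,6-lutidine, dioxane–H2O) gives 2-[4-(benzyloxy)-3,5-dimethoxyphenyl]acetaldehyde F2. Part of it is reduced with NaBH4 to 2-[4-(benzyloxy)-3,5-dimethoxyphenyl]ethanol F3. Appel iodination (I2, PPh3, imidazole) gives 2-(benzyloxy)-5-(2-iodoethyl)-1,3-dimethoxybenzene F4, and PPh3 in hot MeCN gives {2-[4-(benzyloxy)-3,5-dimethoxyphenyl]ethyl}triphenylphosphonium iodide F5. A lithium-free Wittig reaction of the non-stabilised ylide (NaHMDS, THF, −78 °C) with F2 should then deliver the Z-alkene through the kinetically favoured cis-oxaphosphetane, returning to the route at 4.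

3. Step 5. The mono-mesylate may close to the cis-3,4-disubstituted tetrahydrofuran through attack of the remaining hydroxyl before the second sulfonylation. The same ether can arise in step 6 if hydride attacks sulfur and not carbon. The fallback sets out from 8 and avoids oxygenated intermediates altogether. Phenyllithium (2.2 equiv, THF, 0 °C) converts 8 into the dilithium bis(phenylboronate) complex F6, which is not isolated. Photoredox protodeboronation (Ir photocatalyst, thiophenol as hydrogen-atom donor, MeOH–acetone, blue light) is known for primary alkyl pinacol boronates. It oxidises each ate complex to a primary radical at C9 or C9′, which is reduced to the methyl group, returning to the route at 11 with steps 4–6 bypassed.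

**Further compounds**

F1 | step 3 | meso-(2R,3S)-1,4-bis[4-(benzyloxy)-3,5-dimethoxyphenyl]-2,3-bis(1,3,2-benzodioxaborol-2-yl)butane | COc1cc(C[C@@H](B2Oc3ccccc3O2)[C@@H](B2Oc3ccccc3O2)Cc2cc(OC)c(OCc3ccccc3)c(OC)c2)cc(OC)c1OCc1ccccc1
F2 | step 2 | 2-[4-(benzyloxy)-3,5-dimethoxyphenyl]acetaldehyde | COc1cc(CC=O)cc(OC)c1OCc1ccccc1
F3 | step 2 | 2-[4-(benzyloxy)-3,5-dimethoxyphenyl]ethanol | COc1cc(CCO)cc(OC)c1OCc1ccccc1
F4 | step 2 | 2-(benzyloxy)-5-(2-iodoethyl)-1,3-dimethoxybenzene | COc1cc(CCI)cc(OC)c1OCc1ccccc1
F5 | step 2 | {2-[4-(benzyloxy)-3,5-dimethoxyphenyl]ethyl}triphenylphosphonium iodide | COc1cc(CC[P+](c2ccccc2)(c2ccccc2)c2ccccc2)cc(OC)c1OCc1ccccc1.[I-]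
F6 | step 5 | dilithium bis(phenylboronate) complex of 8 (phenyl added to each boron) | [Li+].[Li+].COc1cc(C[C@@H](C[B-]2(c3ccccc3)OC(C)(C)C(C)(C)O2)[C@@H](C[B-]2(c3ccccc3)OC(C)(C)C(C)(C)O2)Cc2cc(OC)c(OCc3ccccc3)c(OC)c2)cc(OC)c1OCc1ccccc1
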